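## Retrosynthetic overview

- The pyranone ring is made last, by 6-endo opening of an (αR,βS)-chalcone epoxide. The chalcone comes from the aldehyde of the lignan core and a protected phloroacetophenone.
- Ring A (C7–O–C9'–C8'–C8) comes from a γ-aryl lactone by reduction and Mitsunobu closure. The lactone (C7, C8) comes from an Evans syn-aldol and the biaryl from a Suzuki coupling.
- Feature: the C7'–H bond of the ring P benzyl ether is benzylic, α to the ether oxygen on C9, and 1,5 to C8' of the lactone. A rhodium carbene at C8' inserts into it, forming C8'–C7' and closing ring B (C7'–O–C9–C8–C8') cis-fused, so C8 sets C8'.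
- The insertion should place ring P endo, so C7' is re-set afterwards: free ring P phenol, DDQ to the C7' ketone, reduction, quinone-methide closure (ring P exo).
- Ring order: lactone, ring B, ring A, ring B re-closed, pyranone.

Key step: step 14

Remark on the chemistry: in this class of insertion the aryl group of the benzyl ether is expected to end up cis to the lactone carbonyl, so 22 is drawn with ring P endo (C7' epimeric to the target). The route does not rely on that centre, because both C7' epimers converge at ketone 26. Compounds 2, 4 and 30 are taken as commercial. Phenols carry benzyl groups (ring P: TIPS) so that the furofuran never meets hot acid.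

## Route

Step 1
Reactants: 1 (S)-4-benzyl-1,3-oxazolidin-2-one; 2 methyl 4-chloro-4-oxobutanoate
Product: 3 methyl 4-[(4S)-4-benzyl-2-oxo-1,3-oxazolidin-3-yl]-4-oxobutanoate
Conditions: n-BuLi, THF, −78 °C; then 2, −78 to 0 °C
Reagents that add atoms: none
Why: N-acylation of the lithiated oxazolidinone by the acid chloride is the standard loading of the auxiliary, and the ester end is inert at low temperature.

Step 2
Reactants: 3 succinate imide; 4 4-(benzyloxy)-3-methoxybenzaldehyde
Product: 6 trans-lactone imide, via syn-aldol adduct 5 (not isolated)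
Conditions: Bu2BOTf, iPr2NEt, CH2Cl2, −78 to 0 °C; pH 7 buffer, MeOH, H2O2; then p-TsOH (cat.), CH2Cl2, rt
Reagents that add atoms: none
Why: Evans syn-aldol through the Z-boron enolate in a closed chair transition state sets C8 and C7 (7S) under control of the (S)-benzyl auxiliary, and the syn adduct lactonises onto the remote methyl ester to give the trans 4,5-disubstituted γ-lactone.

Step 3
Reactants: 6 trans-lactone imide
Product: 8 (2S,3S)-2-[4-(benzyloxy)-3-methoxyphenyl]-5-oxooxolane-3-carboxylic acid, via peroxy acid 7 (not isolated)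
Conditions: LiOH, H2O2, THF/H2O, 0 °C; Na2SO3; HCl to pH 2
Reagents that add atoms: hydrogen peroxide, OO
Why: Hydroperoxide cleaves the exocyclic imide carbonyl selectively (auxiliary removal), any opened lactone re-closes on acidification, and no stereocentre is touched.

Step 4
Reactants: 8 paraconic acid
Product: 9 (4R,5S)-5-[4-(benzyloxy)-3-methoxyphenyl]-4-(hydroxymethyl)oxolan-2-one
Conditions: BH3·SMe2, THF, 0 °C to rt; MeOH
Reagents that add atoms: none
Why: Borane reduces a carboxylic acid through its acyloxyborane much faster than a lactone, so only C9 is reduced (chemoselective borane reduction).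

Step 5
Reactants: 10 5-iodovanillin
Product: 11 3-iodo-5-methoxy-4-[(triisopropylsilyl)oxy]benzaldehyde
Conditions: TIPSOTf, 2,6-lutidine, CH2Cl2, 0 °C
Reagents that add atoms: triisopropylsilyl trifluoromethanesulfonate, CC(C)[Si](OS(=O)(=O)C(F)(F)F)(C(C)C)C(C)C
Why: Silylation of the hindered phenol with the silyl triflate gives a ring P protecting group that fluoride can later remove without touching benzyl ethers.

Step 6
Reactants: 12 3-bromo-4,5-dihydroxybenzaldehyde
Product: 13 3,4-bis(benzyloxy)-5-bromobenzaldehyde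
Conditions: BnBr, K2CO3, DMF, 50 °C
Reagents that add atoms: benzyl bromide, BrCc1ccccc1
Why: Williamson etherification of both catechol hydroxyls.

Step 7
Reactants: 13 dibenzyl bromo aldehyde
Product: 14 2-[3,4-bis(benzyloxy)-5-bromophenyl]-1,3-dioxolane
Conditions: HOCH2CH2OH, p-TsOH (cat.), toluene, reflux (Dean–Stark)
Reagents that add atoms: ethylene glycol, OCCO
Why: Acetalisation with removal of water masks the aldehyde against the hydride, amide base and carbene steps that follow.

Step 8
Reactants: 14 bromo dioxolane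
Product: 15 2-[2,3-bis(benzyloxy)-5-(1,3-dioxolan-2-yl)phenyl]-4,4,5,5-tetramethyl-1,3,2-dioxaborolane
Conditions: B2pin2, PdCl2(dppf), KOAc, 1,4-dioxane, 85 °C
Reagents that add atoms: bis(pinacolato)diboron, CC1(C)OB(B2OC(C)(C)C(C)(C)O2)OC1(C)C
Why: Miyaura borylation of the aryl bromide, with acetate as a base too weak to start homocoupling.

Step 9
Reactants: 15 aryl boronate; 11 aryl iodide
Product: 16 3-[2,3-bis(benzyloxy)-5-(1,3-dioxolan-2-yl)phenyl]-5-methoxy-4-[(triisopropylsilyl)oxy]benzaldehyde
Conditions: Pd(OAc)2, SPhos, K3PO4, toluene/H2O, 80 °C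
Reagents that add atoms: none
Why: Suzuki–Miyaura coupling; the bulky biaryl phosphine handles the two ortho oxygen substituents flanking the new biaryl bond.

Step 10
Reactants: 16 biaryl aldehyde
Product: 17 the corresponding benzyl alcohol
Conditions: NaBH4, MeOH/THF, 0 °C
Reagents that add atoms: none
Why: Borohydride reduction of the only free aldehyde; the other one is masked as the dioxolane.

Step 11
Reactants: 17 biaryl benzyl alcohol
Product: 18 the corresponding benzyl bromide
Conditions: CBr4, PPh3, CH2Cl2, 0 °C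
Reagents that add atoms: carbon tetrabromide, BrC(Br)(Br)Br
Why: Appel bromination is neutral, so the acetal and silyl ether survive.

Step 12
Reactants: 9 hydroxymethyl lactone; 18 biaryl benzyl bromide
Product: 19 (4R,5S)-lactone whose C9 oxygen carries the biaryl benzyl group
Conditions: Ag2O, 4 Å MS, CH2Cl2, rt, dark
Reagents that add atoms: none
Why: Silver-oxide-promoted Williamson etherification forms the ether without a free alkoxide, which would otherwise translactonise onto the lactone carbonyl.

Step 13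
Reactants: 19 lactone ether
Product: 21 α-diazo lactone (carbene precursor), via trifluoroacetyl lactone 20 (not isolated)
Conditions: LiHMDS, THF, −78 °C; CF3CO2CH2CF3; aq. NH4Cl; then MsN3, Et3N, H2O, MeCN, rt
Reagents that add atoms: methanesulfonyl azide, CS(=O)(=O)N=[N+]=[N-]; 2,2,2-trifluoroethyl trifluoroacetate, O=C(OCC(F)(F)F)C(F)(F)F (its trifluoroacetyl group stays only in 20)
Why: Deacylative Regitz diazo transfer: trifluoroacetylation makes C8' acidic enough to accept the diazo group from the sulfonyl azide, and the acyl group leaves as the sulfonyl amide.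

Step 14
Reactants: 21 α-diazo lactone
Product: 22 cis-fused furofuranone (lactone carbonyl at C9', ring G exo, ring P endo)
Conditions: Rh2(OAc)4 (2 mol %), CH2Cl2, reflux, slow addition of 21
Reagents that add atoms: none
Why: Rh2(OAc)4 decomposes the diazo lactone with loss of N2 to an electrophilic rhodium carbene at C8', which inserts into the C7'–H bond of the ring P benzyl ether in a concerted, asynchronous three-centre event (hydride-like transfer, then C8'–C7' bond formation); the closest known reaction type is the dirhodium-catalysed 1,5 C–H insertion of α-diazo-γ-butyrolactones into benzyl ether C–H bonds that gives furofuranones. Ring B closes as a five-membered ring through a six-membered hydrogen-bridged transition state, and because the tether holds C7' over one face of the planar carbene the new ring can only be cis-fused. C8' is therefore controlled by C8 (H8' cis to H8), and this is the stereocentre the route takes from the step. At C7' the aryl group should avoid the carboxylate wall of the catalyst and lie over the lactone carbonyl, so ring P is expected endo (7'R); this centre is not relied upon and is re-set in steps 17 to 20. The step needs 1,5-insertion to win over 1,2-hydride migration from C8 (butenolide), over other C–H bonds and over arene addition; the double activation of C7'–H (benzylic and α to oxygen), its 1,5 position, the weakly electrophilic acetate ligands and slow addition at high dilution secure this.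

Step 15
Reactants: 22 furofuranone
Product: 23 diol (ring B intact; secondary benzylic OH at C7, primary OH at C9')
Conditions: LiAlH4, THF, 0 °C; aqueous work-up
Reagents that add atoms: none
Why: Hydride reduction of the lactone to the 1,4-diol; the C7–O bond is not broken, so C7 stays S, and the ether ring, silyl ether, acetal and benzyl ethers are inert.

Step 16
Reactants: 23 diol
Product: 24 7'-epi furofuran core (rings A and B closed, ring G exo, ring P endo, TIPS on ring P)
Conditions: PPh3, DIAD, THF, 0 °C to rt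
Reagents that add atoms: none
Why: Mitsunobu cyclodehydration activates the primary C9' hydroxyl and the C7 hydroxyl displaces it 5-exo-tet, so ring A closes with retention at C7.

Step 17
Reactants: 24 silyl ether
Product: 25 free ring P phenol
Conditions: Bu4NF, AcOH, THF, 0 °C
Reagents that add atoms: none
Why: Fluoride cleaves the aryl silyl ether only (desilylation), and acetic acid buffers the phenoxide.

Step 18
Reactants: 25 phenol
Product: 26 hydroxy ketone (ring B opened: C7' ketone on C8', CH2OH on C8, ring A intact)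
Conditions: DDQ (1.1 equiv), CH2Cl2/pH 7 buffer, 0 °C
Reagents that add atoms: water, O
Why: DDQ benzylic oxidation: hydride abstraction para to the free phenol gives a quinone-methide-type oxocarbenium ion, water adds and the hemiketal opens to the para-hydroxyaryl ketone, which erases the C7' stereocentre; the benzyl-capped ring G cannot form a quinone methide.

Step 19
Reactants: 26 hydroxy ketone
Product: 27 diol (both C7' epimers)
Conditions: NaBH4, CeCl3·7H2O, MeOH, −20 °C
Reagents that add atoms: none
Why: Luche reduction of the aryl ketone under nearly neutral, cold conditions avoids epimerisation at C8'; the configuration formed at C7' does not matter.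

Step 20
Reactants: 27 diol
Product: 29 furofuran core aldehyde (7S,8R,7'S,8'R; ring P phenol free), via exo furofuran acetal 28 (not isolated)
Conditions: PPTS (cat.), acetone/H2O, 40 °C
Reagents that add atoms: water, O
Why: Acid-catalysed cyclisation through the ring P quinone methide (para-hydroxybenzyl cation): the cation holds H8' in its plane to minimise allylic strain and the C9 hydroxyl adds 5-exo from the C8 side, which sets C7' as S with ring P exo (trans to C9'), as in kinetic quinone-methide closures of furofuran lignans; the same medium hydrolyses the dioxolane.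

Step 21
Reactants: 30 2,4,6-trihydroxyacetophenone
Product: 31 1-[2,4-bis(benzyloxy)-6-hydroxyphenyl]ethanone
Conditions: BnBr (2 equiv), K2CO3, acetone, reflux
Reagents that add atoms: benzyl bromide, BrCc1ccccc1
Why: Williamson etherification stops at two benzyl groups because the last ortho hydroxyl is hydrogen-bonded to the ketone.

Step 22
Reactants: 31 hydroxy acetophenone
Product: 32 1-[2,4-bis(benzyloxy)-6-(methoxymethoxy)phenyl]ethanone
Conditions: NaH, MOMCl, DMF, 0 °C
Reagents that add atoms: chloromethyl methyl ether, COCCl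
Why: Alkylation of the sodium phenoxide places an acid-labile group on the oxygen that will become O1 of the pyranone.

Step 23
Reactants: 29 aldehyde; 32 acetophenone
Product: 33 (E)-chalcone
Conditions: KOH, EtOH/H2O, rt; dilute HCl to pH 6
Reagents that add atoms: none
Why: Claisen–Schmidt condensation gives the conjugated E-enone; the ring P phenoxide is a spectator.

Step 24
Reactants: 33 chalcone
Product: 34 (αR,βS)-trans-epoxide
Conditions: poly-L-leucine, urea·H2O2, DBU, THF, rt
Reagents that add atoms: urea–hydrogen peroxide, NC(N)=O.OO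
Why: Juliá–Colonna epoxidation: the poly-L-leucine helix delivers hydroperoxide to one enone face, setting Cα (future C3) as R and Cβ as S.

Step 25
Reactants: 34 epoxide
Product: 36 penta-O-benzyl (2R,3R)-flavanonol, via 2'-hydroxy epoxide 35 (not isolated)
Conditions: HCl (1 M), MeOH/THF, 0 °C to rt
Reagents that add atoms: none
Why: Mild acid removes the MOM group ortho to the carbonyl, and the freed phenol opens the protonated epoxide 6-endo at the benzylic carbon with inversion, which gives the 2,3-trans (2R,3R) flavanonol while C3 keeps the Cα configuration.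

Step 26
Reactants: 36 benzyl-protected flavanonol
Product: 37 CNP0226398.1
Conditions: H2 (1 atm), Pd/C, EtOAc/MeOH, rt
Reagents that add atoms: none
Why: Hydrogenolysis of the five aryl benzyl ethers is much faster than that of the dialkyl benzylic C–O bonds of rings A and B or of C2–O1, so the reaction is stopped at full debenzylation.

## Compound list

1 | (S)-4-benzyl-1,3-oxazolidin-2-one | O=C1N[C@@H](Cc2ccccc2)CO1 | starting material
2 | methyl 4-chloro-4-oxobutanoate | COC(=O)CCC(Cl)=O | starting material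
3 | methyl 4-[(4S)-4-benzyl-2-oxo-1,3-oxazolidin-3-yl]-4-oxobutanoate | COC(=O)CCC(=O)N1[C@@H](Cc2ccccc2)COC1=O | intermediate
4 | 4-(benzyloxy)-3-methoxybenzaldehyde | COc1cc(C=O)ccc1OCc1ccccc1 | starting material
5 | syn-aldol adduct (imide α-carbon S, carbinol carbon S) | COC(=O)C[C@H](C(=O)N1[C@@H](Cc2ccccc2)COC1=O)[C@H](O)c1ccc(OCc2ccccc2)c(OC)c1 | intermediate (not isolated)
6 | (4S)-4-benzyl-3-{[(2S,3S)-2-(4-benzyloxy-3-methoxyphenyl)-5-oxooxolan-3-yl]carbonyl}-1,3-oxazolidin-2-one | COc1cc([C@H]2OC(=O)C[C@@H]2C(=O)N2[C@@H](Cc3ccccc3)COC2=O)ccc1OCc1ccccc1 | intermediate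
7 | (2S,3S)-2-(4-benzyloxy-3-methoxyphenyl)-5-oxooxolane-3-carboperoxoic acid | COc1cc([C@H]2OC(=O)C[C@@H]2C(=O)OO)ccc1OCc1ccccc1 | intermediate (not isolated)
8 | (2S,3S)-2-(4-benzyloxy-3-methoxyphenyl)-5-oxooxolane-3-carboxylic acid | COc1cc([C@H]2OC(=O)C[C@@H]2C(=O)O)ccc1OCc1ccccc1 | intermediate
9 | (4R,5S)-5-(4-benzyloxy-3-methoxyphenyl)-4-(hydroxymethyl)oxolan-2-one | COc1cc([C@H]2OC(=O)C[C@@H]2CO)ccc1OCc1ccccc1 | intermediate
10 | 5-iodovanillin (4-hydroxy-3-iodo-5-methoxybenzaldehyde) | COc1cc(C=O)cc(I)c1O | starting material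
11 | 3-iodo-5-methoxy-4-[(triisopropylsilyl)oxy]benzaldehyde | COc1cc(C=O)cc(I)c1O[Si](C(C)C)(C(C)C)C(C)C | intermediate
12 | 3-bromo-4,5-dihydroxybenzaldehyde | O=Cc1cc(O)c(O)c(Br)c1 | starting material
13 | 3,4-bis(benzyloxy)-5-bromobenzaldehyde | O=Cc1cc(Br)c(OCc2ccccc2)c(OCc2ccccc2)c1 | intermediate
14 | 2-[3,4-bis(benzyloxy)-5-bromophenyl]-1,3-dioxolane | Brc1cc(C2OCCO2)cc(OCc2ccccc2)c1OCc1ccccc1 | intermediate
15 | 2-[2,3-bis(benzyloxy)-5-(1,3-dioxolan-2-yl)phenyl]-4,4,5,5-tetramethyl-1,3,2-dioxaborolane | CC1(C)OB(c2cc(C3OCCO3)cc(OCc3ccccc3)c2OCc2ccccc2)OC1(C)C | intermediate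
16 | 3-[2,3-bis(benzyloxy)-5-(1,3-dioxolan-2-yl)phenyl]-5-methoxy-4-[(triisopropylsilyl)oxy]benzaldehyde | COc1cc(C=O)cc(-c2cc(C3OCCO3)cc(OCc3ccccc3)c2OCc2ccccc2)c1O[Si](C(C)C)(C(C)C)C(C)C | intermediate
17 | benzyl alcohol of 16 (CHO reduced to CH2OH) | COc1cc(CO)cc(-c2cc(C3OCCO3)cc(OCc3ccccc3)c2OCc2ccccc2)c1O[Si](C(C)C)(C(C)C)C(C)C | intermediate
18 | benzyl bromide of 17 (CH2OH replaced by CH2Br) | COc1cc(CBr)cc(-c2cc(C3OCCO3)cc(OCc3ccccc3)c2OCc2ccccc2)c1O[Si](C(C)C)(C(C)C)C(C)C | intermediate
19 | (4R,5S)-5-(4-benzyloxy-3-methoxyphenyl)-4-[(biaryl-benzyloxy)methyl]oxolan-2-one (biaryl benzyl of 18 on the C9 oxygen) | COc1cc([C@H]2OC(=O)C[C@@H]2COCc2cc(OC)c(O[Si](C(C)C)(C(C)C)C(C)C)c(-c3cc(C4OCCO4)cc(OCc4ccccc4)c3OCc3ccccc3)c2)ccc1OCc1ccccc1 | intermediate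
20 | α-trifluoroacetyl derivative of 19 (at C8') | COc1cc([C@H]2OC(=O)C(C(=O)C(F)(F)F)[C@@H]2COCc2cc(OC)c(O[Si](C(C)C)(C(C)C)C(C)C)c(-c3cc(C4OCCO4)cc(OCc4ccccc4)c3OCc3ccccc3)c2)ccc1OCc1ccccc1 | intermediate (not isolated)
21 | α-diazo lactone (diazo at C8'; C7 S, trans to the C8 side chain) | COc1cc([C@H]2OC(=O)C(=[N+]=[N-])[C@@H]2COCc2cc(OC)c(O[Si](C(C)C)(C(C)C)C(C)C)c(-c3cc(C4OCCO4)cc(OCc4ccccc4)c3OCc3ccccc3)c2)ccc1OCc1ccccc1 | intermediate
22 | cis-fused 2,6-diaryl-3,7-dioxabicyclo[3.3.0]octan-8-one (carbonyl at C9'; ring G exo at C7, ring P endo at C7') | COc1cc([C@H]2OC(=O)[C@H]3[C@@H]2CO[C@H]3c2cc(OC)c(O[Si](C(C)C)(C(C)C)C(C)C)c(-c3cc(C4OCCO4)cc(OCc4ccccc4)c3OCc3ccccc3)c2)ccc1OCc1ccccc1 | intermediate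
23 | diol: all-cis 2-aryl(ring P)-3-(hydroxymethyl)-4-[(S)-hydroxy(ring G)methyl]oxolane | COc1cc([C@@H](O)[C@H]2CO[C@@H](c3cc(OC)c(O[Si](C(C)C)(C(C)C)C(C)C)c(-c4cc(C5OCCO5)cc(OCc5ccccc5)c4OCc4ccccc4)c3)[C@H]2CO)ccc1OCc1ccccc1 | intermediate
24 | 7'-epi furofuran (7S,8R,7'R,8'R; ring P endo; TIPS on ring P) | COc1cc([C@H]2OC[C@H]3[C@@H]2CO[C@H]3c2cc(OC)c(O[Si](C(C)C)(C(C)C)C(C)C)c(-c3cc(C4OCCO4)cc(OCc4ccccc4)c3OCc3ccccc3)c2)ccc1OCc1ccccc1 | intermediate
25 | 7'-epi furofuran with free ring P phenol | COc1cc([C@H]2OC[C@H]3[C@@H]2CO[C@H]3c2cc(OC)c(O)c(-c3cc(C4OCCO4)cc(OCc4ccccc4)c3OCc3ccccc3)c2)ccc1OCc1ccccc1 | intermediate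
26 | hydroxy ketone: ring A oxolane with ring G at C7, CH2OH on C8 and the ring P aroyl group on C8' (cis to CH2OH) | COc1cc([C@H]2OC[C@H](C(=O)c3cc(OC)c(O)c(-c4cc(C5OCCO5)cc(OCc5ccccc5)c4OCc4ccccc4)c3)[C@@H]2CO)ccc1OCc1ccccc1 | intermediate
27 | diol from 26 (C7' carbinol, both epimers) | COc1cc([C@H]2OC[C@H](C(O)c3cc(OC)c(O)c(-c4cc(C5OCCO5)cc(OCc5ccccc5)c4OCc4ccccc4)c3)[C@@H]2CO)ccc1OCc1ccccc1 | intermediate
28 | exo,exo furofuran (7S,8R,7'S,8'R) with dioxolane | COc1cc([C@H]2OC[C@H]3[C@@H]2CO[C@@H]3c2cc(OC)c(O)c(-c3cc(C4OCCO4)cc(OCc4ccccc4)c3OCc3ccccc3)c2)ccc1OCc1ccccc1 | intermediate (not isolated)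
29 | exo,exo furofuran core aldehyde | COc1cc([C@H]2OC[C@H]3[C@@H]2CO[C@@H]3c2cc(OC)c(O)c(-c3cc(C=O)cc(OCc4ccccc4)c3OCc3ccccc3)c2)ccc1OCc1ccccc1 | intermediate
30 | 2,4,6-trihydroxyacetophenone | CC(=O)c1c(O)cc(O)cc1O | starting material
31 | 1-[2,4-bis(benzyloxy)-6-hydroxyphenyl]ethanone | CC(=O)c1c(O)cc(OCc2ccccc2)cc1OCc1ccccc1 | intermediate
32 | 1-[2,4-bis(benzyloxy)-6-(methoxymethoxy)phenyl]ethanone | CC(=O)c1c(OCOC)cc(OCc2ccccc2)cc1OCc1ccccc1 | intermediate
33 | (E)-chalcone from 29 and 32 | COc1cc([C@H]2OC[C@H]3[C@@H]2CO[C@@H]3c2cc(OC)c(O)c(-c3cc(/C=C/C(=O)c4c(OCOC)cc(OCc5ccccc5)cc4OCc4ccccc4)cc(OCc4ccccc4)c3OCc3ccccc3)c2)ccc1OCc1ccccc1 | intermediate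
34 | (αR,βS)-trans-chalcone epoxide | COc1cc([C@H]2OC[C@H]3[C@@H]2CO[C@@H]3c2cc(OC)c(O)c(-c3cc([C@@H]4O[C@H]4C(=O)c4c(OCOC)cc(OCc5ccccc5)cc4OCc4ccccc4)cc(OCc4ccccc4)c3OCc3ccccc3)c2)ccc1OCc1ccccc1 | intermediate
35 | 2'-hydroxy epoxide (MOM group removed) | COc1cc([C@H]2OC[C@H]3[C@@H]2CO[C@@H]3c2cc(OC)c(O)c(-c3cc([C@@H]4O[C@H]4C(=O)c4c(O)cc(OCc5ccccc5)cc4OCc4ccccc4)cc(OCc4ccccc4)c3OCc3ccccc3)c2)ccc1OCc1ccccc1 | intermediate (not isolated)
36 | penta-O-benzyl (2R,3R)-flavanonol (benzyl on ring G O4, both catechol oxygens, O5 and O7) | COc1cc([C@H]2OC[C@H]3[C@@H]2CO[C@@H]3c2cc(OC)c(O)c(-c3cc([C@H]4Oc5cc(OCc6ccccc6)cc(OCc6ccccc6)c5C(=O)[C@@H]4O)cc(OCc4ccccc4)c3OCc3ccccc3)c2)ccc1OCc1ccccc1 | intermediate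
37 | CNP0226398.1 | COc1cc([C@H]2OC[C@H]3[C@@H]2CO[C@@H]3c2cc(OC)c(O)c(-c3cc([C@H]4Oc5cc(O)cc(O)c5C(=O)[C@@H]4O)cc(O)c3O)c2)ccc1O | target

## Step count and risks

Total step count: 26. Longest linear sequence: 19 steps (from 12 through steps 6 to 20 and 23 to 26).

Steps most likely to fail:

1. Step 14. The carbene may be consumed by 1,2-hydride migration from C8 (butenolide formation) or by dimerisation before it reaches the C7'–H bond. The fallback builds the C8'–C7' bond by a polar acyl transfer; it sets out from 9 and 16 and comes back at 22. Aldehyde 16 would be oxidised (NaClO2, NaH2PO4, 2-methyl-2-butene) to the biaryl benzoic acid F1, which is esterified with 9 (EDC·HCl, DMAP) to the benzoate F2. LiHMDS (2.2 equiv, THF, −78 to −20 °C) should then move the aroyl group from oxygen to the lactone α-carbon, an intramolecular Claisen condensation through a five-membered tetrahedral intermediate, to give the hydroxy β-keto lactone F3. F3 closes on its ketone and loses water (p-TsOH cat., toluene, 4 Å MS) to the bicyclic enol ether F4. Homogeneous hydrogenation (H2, [Ir(cod)(PCy3)(py)]PF6, CH2Cl2), which spares benzyl ethers, can add hydrogen to C7' and C8' only from the face that gives a cis-fused bicycle, and this returns 22.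

2. Step 18. Hydride abstraction may not stay at C7': attack at the ring A benzylic ether C7–H or over-oxidation of the electron-rich phenol would erode the yield. The fallback avoids the redox detour; it sets out from 25 and comes back at 28. Heating 25 with DBU in DMF should open ring B reversibly through the phenoxide to the ring P para-quinone methide and re-close it. Only ring P has a free phenol, so C7 cannot respond. This gives an equilibrium mixture of 25 and its C7' epimer 28; 28 is separated, 25 is recycled, and 28 is hydrolysed to 29 under the conditions of step 20.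

3. Step 24. Epoxidation of the twisted, electron-rich 2',6'-dioxygenated enone may be slow and the polyleucine helix may discriminate its faces poorly. The fallback gives up catalyst control; it sets out from 33 and comes back at 34. Weitz–Scheffer epoxidation (H2O2, NaOH, MeOH/THF, 0 °C) would give both trans-epoxides, 34 and the (αS,βR) epoxide F5. Because the lignan part is a single enantiomer these are diastereomers and are separated by chromatography; 34 then enters step 25.

Further compounds
F1 | step 14 | 3-[2,3-bis(benzyloxy)-5-(1,3-dioxolan-2-yl)phenyl]-5-methoxy-4-[(triisopropylsilyl)oxy]benzoic acid | COc1cc(C(=O)O)cc(-c2cc(C3OCCO3)cc(OCc3ccccc3)c2OCc2ccccc2)c1O[Si](C(C)C)(C(C)C)C(C)C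
F2 | step 14 | benzoate ester of 9 with F1 (aroyl group on the C9 oxygen) | COc1cc([C@H]2OC(=O)C[C@@H]2COC(=O)c2cc(OC)c(O[Si](C(C)C)(C(C)C)C(C)C)c(-c3cc(C4OCCO4)cc(OCc4ccccc4)c3OCc3ccccc3)c2)ccc1OCc1ccccc1
F3 | step 14 | hydroxy β-keto lactone (aroyl group on C8', free CH2OH on C8) | COc1cc([C@H]2OC(=O)C(C(=O)c3cc(OC)c(O[Si](C(C)C)(C(C)C)C(C)C)c(-c4cc(C5OCCO5)cc(OCc5ccccc5)c4OCc4ccccc4)c3)[C@@H]2CO)ccc1OCc1ccccc1
F4 | step 14 | bicyclic enol ether (C7'=C8' double bond; 2-aryl-3,7-dioxabicyclo[3.3.0]oct-1-en-8-one) | COc1cc([C@H]2OC(=O)C3=C(c4cc(OC)c(O[Si](C(C)C)(C(C)C)C(C)C)c(-c5cc(C6OCCO6)cc(OCc6ccccc6)c5OCc5ccccc5)c4)OC[C@H]23)ccc1OCc1ccccc1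
F0 | step 18 | none | none
F5 | step 24 | (αS,βR)-trans-chalcone epoxide, diastereomer of 34 | COc1cc([C@H]2OC[C@H]3[C@@H]2CO[C@@H]3c2cc(OC)c(O)c(-c3cc([C@H]4O[C@@H]4C(=O)c4c(OCOC)cc(OCc5ccccc5)cc4OCc4ccccc4)cc(OCc4ccccc4)c3OCc3ccccc3)c2)ccc1OCc1ccccc1
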